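**Plan**
- Retrosynthesis: the O7–S bond and the protecting groups on O4' (benzyl) and O5/O7 (acetals) are cut first. O1–C2 of ring C is cut next, which opens the flavone to an ortho-hydroxyaryl ynone.
- The ynone is cut at O1–C8a and C4–C4a. C8a and C4a are neighbouring carbons of ring A and C4a is flanked by the C5 oxygen, so a ring-A aryne across C4a–C8a is polarised in the sense needed to take up the carboxyl C–O bond of an arylpropiolic acid. O1 and C4 both come from the CO2H group.
- Forward: ring A is elaborated from phloroglucinol into a silyl triflate and ring B arrives in 4-benzyloxyphenylpropiolic acid. The aryne insertion joins them without closing a ring, and ring C then closes by 6-endo addition of O1 to C2.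
- Endgame: acetal removal, sulfation of O7 (O5 is chelated to the C4 carbonyl, O4' is benzylated), hydrogenolysis.
- Stereochemistry: the target has no stereocentre and none is created.

Key step: step 5

Assumption: the target is taken as the free hydrogen sulfate as drawn; because aryl hydrogen sulfates lose SO3 under acid, the sulfate is carried as its sodium salt and protonated only in the last operation.

**Step 1**
Reactants: 1 phloroglucinol (benzene-1,3,5-triol); 2 chloromethyl methyl ether
Product: 3 3,5-bis(methoxymethoxy)phenol
Conditions: NaH (2.0 equiv), DMF, 0 °C; 2 (2.0 equiv), 0 °C → rt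
Reagents that add atoms: none
Why: Williamson O-alkylation of the sodium phenoxides with a hard alkoxymethyl chloride; the three hydroxyls are equivalent, so the bis-ether should be the main component of a statistical mixture, separable on silica gel from the mono-ether (returned to the reaction) and the tris-ether.

**Step 2**
Reactants: 3 3,5-bis(methoxymethoxy)phenol
Product: 4 2-bromo-3,5-bis(methoxymethoxy)phenol
Conditions: NBS (1.0 equiv), i-Pr2NH (10 mol %), CH2Cl2, –78 °C → 0 °C
Reagents that add atoms: N-bromosuccinimide, O=C1CCC(=O)N1Br
Why: Amine-mediated electrophilic ortho-bromination of a phenol: the N-bromoamine hydrogen-bonded to the hydroxyl delivers bromine to C2 (C2 and C6 are equivalent), C4 is screened by two acetal ethers, and one equivalent of reagent at low temperature should hold the reaction at the monobromide.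

**Step 3**
Reactants: 4 2-bromo-3,5-bis(methoxymethoxy)phenol
Product: 7 3,5-bis(methoxymethoxy)-2-(trimethylsilyl)phenyl trifluoromethanesulfonate, via aryl trimethylsilyl ether 5 (not isolated), via lithium 2-silylphenoxide 6 (not isolated)
Conditions: HMDS, THF, 65 °C, evaporate; n-BuLi, THF, –78 °C; Tf2O, –78 °C → 0 °C
Reagents that add atoms: hexamethyldisilazane, C[Si](C)(C)N[Si](C)(C)C; trifluoromethanesulfonic anhydride, O=S(=O)(OS(=O)(=O)C(F)(F)F)C(F)(F)F
Why: O-silylation, bromine–lithium exchange and retro-Brook 1,3 O-to-C silyl migration place silicon on C2, and the lithium phenoxide released is triflated in the same flask; this is the standard sequence to ortho-silylaryl triflates, and the acetal ethers tolerate n-BuLi and cold Tf2O.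

**Step 4**
Reactants: 8 1-(benzyloxy)-4-ethynylbenzene
Product: 11 3-[4-(benzyloxy)phenyl]prop-2-ynoic acid, via lithium acetylide 9 (not isolated), via lithium arylpropiolate 10 (not isolated)
Conditions: n-BuLi, THF, –78 °C; CO2 (gas), –78 °C → rt; 1 M HCl
Reagents that add atoms: carbon dioxide, O=C=O
Why: Deprotonation of the terminal alkyne and carboxylation of the lithium acetylide, a standard route to arylpropiolic acids that leaves the benzyl ether untouched.

**Step 5**
Reactants: 11 3-[4-(benzyloxy)phenyl]prop-2-ynoic acid; 7 3,5-bis(methoxymethoxy)-2-(trimethylsilyl)phenyl trifluoromethanesulfonate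
Product: 15 3-[4-(benzyloxy)phenyl]-1-[2-hydroxy-4,6-bis(methoxymethoxy)phenyl]prop-2-yn-1-one, via potassium arylpropiolate 12 (not isolated), via 3,5-bis(methoxymethoxy)benzyne 13 (not isolated), via potassium phenoxide 14 (not isolated)
Conditions: 11 (1.3 equiv), KH (1.3 equiv), THF, 0 °C; then 7 (1.0 equiv), KF, 18-crown-6, THF, 0 °C → rt; AcOH, –40 °C
Reagents that add atoms: none
Why: Fluoride attacks silicon in 7 and the aryl anion expels triflate to give aryne 13, whose strained bond lies between the future C8a and C4a; an oxygen of carboxylate 12 bonds to C8a, the aryne carbon meta to the C5 acetal oxygen, because that oxygen widens the internal angle at C8a and inductively stabilises the negative charge that builds up next to it on C4a. The C4a carbanion then adds to the carbonyl of the newly made aryl ester in a four-centre step, and the strained alkoxide opens towards phenoxide 14, so that the alkynoyl group ends on C4a and the former carboxyl oxygen becomes O1 (an anionic Fries-type 1,3 O-to-C acyl shift). The closest known reaction type is the fluoride-induced insertion of arynes into the C–O bond of carboxylic acids to give ortho-hydroxyaryl ketones; here the carboxylate is preformed with KH so that no proton donor is present to trap the aryl anion as the plain aryl ester, which also allows a soluble fluoride at room temperature and spares the heat-sensitive propiolate from decarboxylation. No ring is closed and no stereocentre is formed: addition of the phenoxide oxygen to the ynone would have to leave an unstabilised vinyl anion at C3 with nothing in the aprotic medium to protonate it, and the cold AcOH quench protonates oxygen first. The step needs regioselectivity (oxygen to C8a, acyl to C4a), secured by the C5 oxygen beside C4a with the remote C7 oxygen exerting only a weak opposing influence, and chemoselectivity for 1,2-attack of the aryl anion on the ester carbonyl over the alkyne, secured by the carbonyl carbon lying directly beside the in-plane carbanion.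

**Step 6**
Reactants: 15 3-[4-(benzyloxy)phenyl]-1-[2-hydroxy-4,6-bis(methoxymethoxy)phenyl]prop-2-yn-1-one
Product: 16 4'-(benzyloxy)-5,7-bis(methoxymethoxy)flavone (2-[4-(benzyloxy)phenyl]-5,7-bis(methoxymethoxy)-4H-chromen-4-one)
Conditions: DMAP (20 mol %), DMF, rt
Reagents that add atoms: none
Why: Nucleophile-catalysed 6-endo cyclisation of an ortho-alkynoylphenol: conjugate addition of DMAP to the ynone and proton transfer set up an addition–elimination of the phenol oxygen at C2, a pathway that leads to the six-membered pyranone and should suppress the 5-exo closure to the aurone.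

**Step 7**
Reactants: 16 4'-(benzyloxy)-5,7-bis(methoxymethoxy)flavone
Product: 17 4'-(benzyloxy)-5,7-dihydroxyflavone (4'-O-benzylapigenin)
Conditions: HCl (2 M in MeOH), THF, 50 °C
Reagents that add atoms: none
Why: Acid-catalysed acetal exchange with methanol removes both methoxymethyl ethers as dimethoxymethane, while the benzyl ether and the flavone core are stable to methanolic HCl.

**Step 8**
Reactants: 17 4'-(benzyloxy)-5,7-dihydroxyflavone
Product: 19 sodium 4'-(benzyloxy)-5-hydroxyflavon-7-yl sulfate, via pyridinium 7-sulfate salt 18 (not isolated)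
Conditions: SO3·pyridine (3 equiv), pyridine, rt; aq NaHCO3; C18 chromatography
Reagents that add atoms: sulfur trioxide–pyridine complex, O=S(=O)([O-])[n+]1ccccc1; sodium hydrogencarbonate, [Na+].OC([O-])=O
Why: O-sulfation of a phenol with an amine–SO3 complex: O7 is the free, acidic phenol, whereas O5 is tied up in a hydrogen bond to the C4 carbonyl and O4' is benzylated, so a single sulfate should enter at O7 and is isolated as its sodium salt.

**Step 9**
Reactants: 19 sodium 4'-(benzyloxy)-5-hydroxyflavon-7-yl sulfate
Product: 21 apigenin 7-sulfate (5-hydroxy-2-(4-hydroxyphenyl)-4-oxo-4H-chromen-7-yl hydrogen sulfate), via sodium apigenin 7-sulfate 20 (not isolated)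
Conditions: H2 (1 atm), 10% Pd/C, MeOH–H2O, rt; filter; aq HCl (1.0 equiv), 0 °C; C18 desalting, freeze-drying
Reagents that add atoms: none
Why: Hydrogenolysis of the benzyl aryl ether over palladium on carbon at atmospheric pressure should leave the flavone C2–C3 double bond and the sulfate salt intact, and brief cold protonation followed by reversed-phase desalting gives the hydrogen sulfate.

**Compound list**
1 | phloroglucinol (benzene-1,3,5-triol) | Oc1cc(O)cc(O)c1 | starting material
2 | chloromethyl methyl ether | COCCl | starting material
3 | 3,5-bis(methoxymethoxy)phenol | COCOc1cc(O)cc(OCOC)c1 | intermediate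
4 | 2-bromo-3,5-bis(methoxymethoxy)phenol | COCOc1cc(O)c(Br)c(OCOC)c1 | intermediate
5 | [2-bromo-3,5-bis(methoxymethoxy)phenoxy]trimethylsilane (not isolated) | COCOc1cc(O[Si](C)(C)C)c(Br)c(OCOC)c1 | intermediate
6 | lithium 3,5-bis(methoxymethoxy)-2-(trimethylsilyl)phenoxide (not isolated) | [Li+].[O-]c1cc(OCOC)cc(OCOC)c1[Si](C)(C)C | intermediate
7 | 3,5-bis(methoxymethoxy)-2-(trimethylsilyl)phenyl trifluoromethanesulfonate | COCOc1cc(OCOC)c([Si](C)(C)C)c(OS(=O)(=O)C(F)(F)F)c1 | intermediate
8 | 1-(benzyloxy)-4-ethynylbenzene | C#Cc1ccc(OCc2ccccc2)cc1 | starting material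
9 | lithium [4-(benzyloxy)phenyl]acetylide (not isolated) | [Li]C#Cc1ccc(OCc2ccccc2)cc1 | intermediate
10 | lithium 3-[4-(benzyloxy)phenyl]prop-2-ynoate (not isolated) | [Li+].[O-]C(=O)C#Cc1ccc(OCc2ccccc2)cc1 | intermediate
11 | 3-[4-(benzyloxy)phenyl]prop-2-ynoic acid | OC(=O)C#Cc1ccc(OCc2ccccc2)cc1 | intermediate
12 | potassium 3-[4-(benzyloxy)phenyl]prop-2-ynoate (not isolated) | [K+].[O-]C(=O)C#Cc1ccc(OCc2ccccc2)cc1 | intermediate
13 | 3,5-bis(methoxymethoxy)benzyne (not isolated) | COCOC1=CC#CC(OCOC)=C1 | intermediate
14 | potassium 2-{3-[4-(benzyloxy)phenyl]prop-2-ynoyl}-3,5-bis(methoxymethoxy)phenoxide (not isolated) | [K+].[O-]c1cc(OCOC)cc(OCOC)c1C(=O)C#Cc1ccc(OCc2ccccc2)cc1 | intermediate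
15 | 3-[4-(benzyloxy)phenyl]-1-[2-hydroxy-4,6-bis(methoxymethoxy)phenyl]prop-2-yn-1-one | O=C(C#Cc1ccc(OCc2ccccc2)cc1)c1c(O)cc(OCOC)cc1OCOC | intermediate
16 | 4'-(benzyloxy)-5,7-bis(methoxymethoxy)flavone | O=c1cc(-c2ccc(OCc3ccccc3)cc2)oc2cc(OCOC)cc(OCOC)c12 | intermediate
17 | 4'-(benzyloxy)-5,7-dihydroxyflavone | O=c1cc(-c2ccc(OCc3ccccc3)cc2)oc2cc(O)cc(O)c12 | intermediate
18 | pyridinium 4'-(benzyloxy)-5-hydroxyflavon-7-yl sulfate (not isolated) | [O-]S(=O)(=O)Oc1cc(O)c2c(c1)oc(-c1ccc(OCc3ccccc3)cc1)cc2=O.c1cc[nH+]cc1 | intermediate
19 | sodium 4'-(benzyloxy)-5-hydroxyflavon-7-yl sulfate | [Na+].[O-]S(=O)(=O)Oc1cc(O)c2c(c1)oc(-c1ccc(OCc3ccccc3)cc1)cc2=O | intermediate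
20 | sodium apigenin 7-sulfate (not isolated) | [Na+].[O-]S(=O)(=O)Oc1cc(O)c2c(c1)oc(-c1ccc(O)cc1)cc2=O | intermediate
21 | apigenin 7-sulfate | O=c1cc(-c2ccc(O)cc2)oc2cc(OS(=O)(=O)O)cc(O)c12 | target

**Step count**
Total: 9 steps. Longest linear sequence: 8 steps (steps 1, 2, 3, 5, 6, 7, 8, 9); step 4 is a one-step branch.

**Steps most likely to fail**

Step 5. Three processes may intervene. The aryl anion may be protonated before it reaches the ester carbonyl (adventitious proton sources, hydrogen abstraction from the crown ether), so that the sequence stops at O-arylation. The product phenoxide may compete with the carboxylate for a second aryne. The phenoxide may also close prematurely onto the ynone in the 5-exo sense. The fallback sets out from phenol 3 and comes back to the route at ynone 15. Magnesium-mediated ortho-formylation of 3 (MgCl2, Et3N, paraformaldehyde, MeCN, reflux) should give 2-hydroxy-4,6-bis(methoxymethoxy)benzaldehyde F1, since this formylation takes place only ortho to the free hydroxyl. Two equivalents of lithium acetylide 9 (from 8 and n-BuLi, THF, –78 °C) add to the aldehyde to give racemic 3-[4-(benzyloxy)phenyl]-1-[2-hydroxy-4,6-bis(methoxymethoxy)phenyl]prop-2-yn-1-ol F2. Its carbinol centre is removed at once by MnO2 in CH2Cl2, which oxidises the benzylic propargylic alcohol to 15.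

Step 2. Bromination may take place at C4, para to the hydroxyl, or twice, giving isomers that are hard to separate and that would carry the silyl group to the wrong carbon. The fallback sets out from 3 and comes back at silyl triflate 7, and fixes the site by directed ortho-metalation. Carbamoylation (ClC(O)NEt2, NaH, THF) gives 3,5-bis(methoxymethoxy)phenyl N,N-diethylcarbamate F3. Lithiation with s-BuLi and TMEDA in THF at –78 °C, directed jointly by the carbamate and the neighbouring acetal ether to C2, and a TMSCl quench give 3,5-bis(methoxymethoxy)-2-(trimethylsilyl)phenyl N,N-diethylcarbamate F4. LiAlH4 in THF cleaves the carbamate reductively to 3,5-bis(methoxymethoxy)-2-(trimethylsilyl)phenol F5, and Tf2O with pyridine in CH2Cl2 at 0 °C gives 7.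

Step 8. Sulfation of the poorly soluble phenol may stall, the sulfate may be partly lost on concentration from pyridine, and pyridinium and inorganic sulfate salts may be carried over and slow the palladium catalyst of step 9. The fallback sets out from 17 and comes back at sodium salt 19, and carries the sulfate through purification as a neutral diester. 2,2,2-Trichloroethyl chlorosulfate (Et3N, DMAP, THF, 0 °C → rt) converts 17 into 4'-(benzyloxy)-5-hydroxyflavon-7-yl 2,2,2-trichloroethyl sulfate F6, which can be chromatographed on silica gel. Zn dust and HCO2NH4 in MeOH remove the trichloroethyl group by reductive β-elimination to give ammonium 4'-(benzyloxy)-5-hydroxyflavon-7-yl sulfate F7. One equivalent of NaHCO3 in water followed by evaporation exchanges ammonium for sodium and gives 19.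

**Further compounds**
F1 | step 5 | 2-hydroxy-4,6-bis(methoxymethoxy)benzaldehyde | O=Cc1c(O)cc(OCOC)cc1OCOC
F2 | step 5 | 3-[4-(benzyloxy)phenyl]-1-[2-hydroxy-4,6-bis(methoxymethoxy)phenyl]prop-2-yn-1-ol (racemic) | OC(C#Cc1ccc(OCc2ccccc2)cc1)c1c(O)cc(OCOC)cc1OCOC
F3 | step 2 | 3,5-bis(methoxymethoxy)phenyl N,N-diethylcarbamate | CCN(CC)C(=O)Oc1cc(OCOC)cc(OCOC)c1
F4 | step 2 | 3,5-bis(methoxymethoxy)-2-(trimethylsilyl)phenyl N,N-diethylcarbamate | CCN(CC)C(=O)Oc1cc(OCOC)cc(OCOC)c1[Si](C)(C)C
F5 | step 2 | 3,5-bis(methoxymethoxy)-2-(trimethylsilyl)phenol | COCOc1cc(O)c([Si](C)(C)C)c(OCOC)c1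
F6 | step 8 | 4'-(benzyloxy)-5-hydroxyflavon-7-yl 2,2,2-trichloroethyl sulfate | O=c1cc(-c2ccc(OCc3ccccc3)cc2)oc2cc(OS(=O)(=O)OCC(Cl)(Cl)Cl)cc(O)c12
F7 | step 8 | ammonium 4'-(benzyloxy)-5-hydroxyflavon-7-yl sulfate | [NH4+].[O-]S(=O)(=O)Oc1cc(O)c2c(c1)oc(-c1ccc(OCc3ccccc3)cc1)cc2=O
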